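The runs are simulated with constants of no real substance.

Read the plateaus.

| flask | starting material | gas phase | remark | time |
|---|---|---|---|---|
| south-east | 0.56 M | 15 mM (held) | run made earlier |  |
| north | 0.88 M | 15 mM (held) | run made earlier |  |
| flask | 0.40 M | 15 mM (held) |  | 2.0 d |

- south-east (time / h: target / %): 2.00: 29.5; 6.00: 44.5; 10.0: 44.6; 15.0: 45.3; 20.0: 45.7; 30.0: 45.2
- north (time / h: target / %): 2.50: 28.7; 4.00: 37.3; 6.00: 40.5; 10.0: 42.6; 20.0: 41.6; 30.0: 40.9

(each reading ± 0.5 percentage points)

- at the start none of the gas phase is in solution
- the reaction counts as stopped when no species that holds the starting material changes by six tenths of a point or more over the second half of the time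

- which holds at 2.0 d: what has brought the reaction to rest, or that it has not come to rest (forward and back rates have come level / it is still moving / all of the starting material has reacted)
- amount of target at 2.0 d, in percent of the starting material charged

Does the target stop? Yes. From 10.0 h the south-east run averages 45.2 %, and from 10.0 h the north run averages 41.7 %.

What stopped it? I judge that it was not level rates. A back step with two partners should quicken with charge, yet the first reading of each run gives a time constant of 1.89 h south-east and 2.14 h north, which is longer, if anything. Those are readings, with their scatter.

So what do you carry? The shortfall ratio reads 1.21 south-east and 1.40 north: a selectivity factor, the part of the charge missing from the plateau divided by the plateau itself.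

Solve the ends. My picture is a second path competing with the gas. At a heavy charge, gas transfer would lag and the ratio would grow with c(starting material), between these runs at 0.580 M⁻¹. At a dilute charge, dissolved gas would stay near saturation and the ratio would tend to a constant, which the extrapolated runs put at 0.887. Join them as a straight line.

Two points make any line. Isn't that weak? Yes, and the flask is the test.

Your answer? At 0.40 M the ratio is 1.12, so the target is 47.2 %. The flask's 2.0 d is 25.4 south-east time constants, which by my estimate leaves <0.001 % of the starting material, so I say it has all reacted.

The forecast gives 48 % and "forward and back rates have come level": “Two days is far beyond the relaxation time”. Its target stands 0.80 percentage points above mine, and our ends differ.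

The flask gives 47.3 %, and all of the starting material has reacted.

    gas phase ⇌ dissolved gas, rate k1*(csat - [dissolved gas]) (kL = 0.00480 s⁻¹)
    starting material → side product (k = 8.70 × 10⁻⁵ s⁻¹)
    starting material + dissolved gas → target (k = 0.00680 M⁻¹ s⁻¹)

This flask is at rest with 0 % of its starting material left, not at level rates. Its 52.7 % of side product is the shortfall, a ratio to target of 1.11 against the 1.12 reckoned. The same line at 1.0 M gives 40.5 % of target, and that neighbour flask stores 41.2 %. In this flask the starting material stands at 0.194 % after 0.400 d and at 0 % after 1.00 d. Ten times the time changes nothing: after 20.0 d the target in this flask still stands at 47.3 %.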